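Both prenyl groups are disconnected at their aryl–CH2 bonds (C6–C1'' on ring A, C2'–C1'' on ring B) back to tertiary 1,1-dimethylallyl ethers on O5 and O3' of (2S)-hesperetin. The key step exploits that each of these oxygens has only one ortho carbon able to rearomatise: O5 is flanked by ring-fusion carbon C4a and C6, O3' by methoxylated C4' and C2'. One heating therefore moves both five-carbon units from oxygen to carbon by [3,3] shifts with allylic transposition, giving the two linear prenyl groups while C2 stays untouched. The precursor is the 7-O-MOM flavanone bearing both reverse-prenyl ethers, made by copper-catalysed propargylation and semi-hydrogenation.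

Key step: step 4

Remark 1: the purchased (2S)-hesperetin is assumed to be enantiopure; this is to be confirmed by chiral HPLC before use, because every later step only conserves C2.
Remark 2: steps 2–4 each convert two sites in one operation; the unchelated, less shielded ring B site is assumed to react first in steps 2 and 3 and the ring A ether to shift first in step 4. The numbered half-converted intermediates follow this assumption, and the opposite order leads to the same products.

Step 1
Reactants: 1 (2S)-hesperetin; 2 chloromethyl methyl ether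
Product: 3 (2S)-7-O-(methoxymethyl)hesperetin
Conditions: MOMCl (1.1 equiv), i-Pr2NEt (1.3 equiv), THF, 0 °C to rt
Reagents that add atoms: chloromethyl methyl ether, COCCl
Why: Williamson-type O-alkylation (MOM protection) should take only the 7-OH, the most acidic phenol because it is para to the C4 carbonyl, while the 5-OH is held in a hydrogen bond to C4=O, the 3'-OH is a much weaker acid, and the mild amine base leaves C2 untouched.

Step 2
Reactants: 3 (2S)-7-O-(methoxymethyl)hesperetin; 4 3-chloro-3-methylbut-1-yne
Product: 6 (2S)-7-O-MOM-5,3'-bis-O-(2-methylbut-3-yn-2-yl)hesperetin, via 3'-O-mono(2-methylbut-3-yn-2-yl) ether 5 (not isolated)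
Conditions: 4 (3 equiv), DBU (2.2 equiv, slow addition), CuCl2·2H2O (2 mol%), MeCN, −5 to 0 °C, Ar
Reagents that add atoms: 3-chloro-3-methylbut-1-yne, CC(C)(Cl)C#C
Why: Copper-catalysed propargylic etherification of phenols with a tertiary propargyl chloride (a copper acetylide/allenylidene captured at its tertiary carbon by the phenoxide) tolerates hindered and ortho-acyl phenols, the free 3'-OH reacting before the chelated 5-OH, and because DBU is kept below the amount of chloride no free amidine should remain to open ring C by retro-oxa-Michael reaction, so C2 keeps its configuration.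

Step 3
Reactants: 6 (2S)-7-O-MOM-5,3'-bis-O-(2-methylbut-3-yn-2-yl)hesperetin
Product: 8 (2S)-7-O-MOM-5,3'-bis-O-(2-methylbut-3-en-2-yl)hesperetin, via 3'-ene-5-yne half-reduced ether 7 (not isolated)
Conditions: H2 (1 atm), Pd/CaCO3 poisoned with Pb(OAc)2 (Lindlar catalyst), quinoline, EtOAc, rt, stopped after 2 equiv H2; crude product used without delay
Reagents that add atoms: none
Why: Lindlar semi-hydrogenation stops at the alkene because the lead- and quinoline-poisoned palladium surface binds terminal alkynes far more strongly than the resulting vinyl groups, while the ketone, the MOM acetal and the aryl ethers are inert and no stereocentre is touched.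

Step 4
Reactants: 8 (2S)-7-O-MOM-5,3'-bis-O-(2-methylbut-3-en-2-yl)hesperetin
Product: 10 (2S)-7-O-MOM-6,2'-diprenylhesperetin, via 6-prenyl 3'-O-(1,1-dimethylallyl) ether 9 (not isolated)
Conditions: PhMe (degassed, 0.02 M), 110 °C, sealed tube
Reagents that add atoms: none
Why: Each tertiary allyl aryl ether undergoes a concerted aromatic Claisen rearrangement through a chair-like six-membered transition state in which the terminal CH2 of the vinyl group bonds to the open ortho carbon while the O–CMe2 bond breaks, and the resulting ortho-cyclohexadienone enolises to the phenol; the allylic transposition turns each 1,1-dimethylallyl group into a linear 3-methylbut-2-enyl group, forming C6–C1'' on ring A (expected first, via 9) and C2'–C1'' on ring B. The closest known reaction type is the thermal Claisen rearrangement of aryl 1,1-dimethylallyl ethers to ortho-prenylphenols, established on flavonoid, xanthone and coumarin cores. No ring is closed and no stereocentre is created; C2 is a spectator and sees neither acid nor base. The step needs site selectivity (C6 not C8, C2' not C6'), which the substrate secures because the second ortho carbon of O5 is the ring-fusion carbon C4a and that of O3' is the methoxylated C4', so a shift to either gives a dienone that cannot tautomerise and mainly reverts. The freed 5-OH is tied up in a hydrogen bond to C4=O and O7 stays capped by MOM, so no phenol should add to the new prenyl alkenes, and holding the bath near 110 °C in a neutral, degassed, dilute medium should keep the para Claisen–Cope shift and ionisation of the tertiary ethers (loss of isoprene) in the background.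

Step 5
Reactants: 10 (2S)-7-O-MOM-6,2'-diprenylhesperetin
Product: 11 (2S)-6,2'-diprenylhesperetin (target CNP0306216.1)
Conditions: HCl (1.25 M in MeOH, 3 equiv), MeOH, rt to 40 °C, short; NaHCO3 quench
Reagents that add atoms: none
Why: Acid-catalysed acetal exchange (MOM cleavage) in methanol releases the 7-phenol and dimethoxymethane far faster than the trisubstituted alkenes are protonated, so brief, cool exposure followed by a bicarbonate quench should spare both prenyl groups and the C2 centre.

Compound list
1 | (2S)-hesperetin, (2S)-5,7-dihydroxy-2-(3-hydroxy-4-methoxyphenyl)chroman-4-one | COc1ccc([C@@H]2CC(=O)c3c(O)cc(O)cc3O2)cc1O | starting material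
2 | chloromethyl methyl ether (MOMCl) | COCCl | starting material
3 | (2S)-5-hydroxy-2-(3-hydroxy-4-methoxyphenyl)-7-(methoxymethoxy)chroman-4-one | COc1ccc([C@@H]2CC(=O)c3c(O)cc(OCOC)cc3O2)cc1O | intermediate
4 | 3-chloro-3-methylbut-1-yne | CC(C)(Cl)C#C | starting material
5 | (2S)-5-hydroxy-2-[4-methoxy-3-(2-methylbut-3-yn-2-yloxy)phenyl]-7-(methoxymethoxy)chroman-4-one | COc1ccc([C@@H]2CC(=O)c3c(O)cc(OCOC)cc3O2)cc1OC(C)(C)C#C | intermediate (not isolated)
6 | (2S)-2-[4-methoxy-3-(2-methylbut-3-yn-2-yloxy)phenyl]-7-(methoxymethoxy)-5-(2-methylbut-3-yn-2-yloxy)chroman-4-one | COc1ccc([C@@H]2CC(=O)c3c(OC(C)(C)C#C)cc(OCOC)cc3O2)cc1OC(C)(C)C#C | intermediate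
7 | (2S)-2-[4-methoxy-3-(2-methylbut-3-en-2-yloxy)phenyl]-7-(methoxymethoxy)-5-(2-methylbut-3-yn-2-yloxy)chroman-4-one | COc1ccc([C@@H]2CC(=O)c3c(OC(C)(C)C#C)cc(OCOC)cc3O2)cc1OC(C)(C)C=C | intermediate (not isolated)
8 | (2S)-2-[4-methoxy-3-(2-methylbut-3-en-2-yloxy)phenyl]-7-(methoxymethoxy)-5-(2-methylbut-3-en-2-yloxy)chroman-4-one (Claisen precursor) | COc1ccc([C@@H]2CC(=O)c3c(OC(C)(C)C=C)cc(OCOC)cc3O2)cc1OC(C)(C)C=C | intermediate
9 | (2S)-5-hydroxy-2-[4-methoxy-3-(2-methylbut-3-en-2-yloxy)phenyl]-7-(methoxymethoxy)-6-(3-methylbut-2-enyl)chroman-4-one | COc1ccc([C@@H]2CC(=O)c3c(O)c(CC=C(C)C)c(OCOC)cc3O2)cc1OC(C)(C)C=C | intermediate (not isolated)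
10 | (2S)-5-hydroxy-2-[3-hydroxy-4-methoxy-2-(3-methylbut-2-enyl)phenyl]-7-(methoxymethoxy)-6-(3-methylbut-2-enyl)chroman-4-one | COc1ccc([C@@H]2CC(=O)c3c(O)c(CC=C(C)C)c(OCOC)cc3O2)c(CC=C(C)C)c1O | intermediate
11 | (2S)-5,7-dihydroxy-2-[3-hydroxy-4-methoxy-2-(3-methylbut-2-enyl)phenyl]-6-(3-methylbut-2-enyl)chroman-4-one | COc1ccc([C@@H]2CC(=O)c3c(O)c(CC=C(C)C)c(O)cc3O2)c(CC=C(C)C)c1O | target

Total step count: 5. Longest linear sequence: 5 steps (1 → 3 → 6 → 8 → 10 → 11).

Steps most likely to fail

Step 4. The double shift may stall or go astray: the tertiary ethers may ionise and lose isoprene, the shift into the crowded C2' may lag, or a para Claisen–Cope excursion to C8 or C6' may set in. The fallback sets out from 3 and replaces the reverse-prenyl ethers by primary allyl ethers, which cannot fragment. Mitsunobu O-allylation of both phenols (allyl alcohol, PPh3, DIAD, THF, 0 °C to rt; neutral, known for the chelated 5-OH of flavanones) should give (2S)-7-O-MOM-5,3'-di-O-allylhesperetin F2. Thermal aromatic Claisen rearrangement (1,2-dichlorobenzene, 180 °C) then moves the allyl groups to C6 and C2', as is well known for 5-O-allylflavonoids and for allyl ethers of isovanillin, giving (2S)-6,2'-diallyl-7-O-MOM-hesperetin F3. Olefin cross-metathesis with excess 2-methylbut-2-ene (second-generation Grubbs catalyst, CH2Cl2, 40 °C) converts both allyl groups into prenyl groups and comes back to the route at 10.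

Step 2. Etherification of the hydrogen-bonded 5-OH may be sluggish, and DBU may open ring C by retro-oxa-Michael reaction, which would erode the C2 configuration. The fallback sets out from 3 and uses a palladium-catalysed decarboxylative O-tert-prenylation (Tsuji–Trost type) with commercial tert-butyl 2-methylbut-3-en-2-yl carbonate and Pd(PPh3)4 (zerovalent palladium) in THF at 0 °C. It needs no amine base and forms the branched allyl ethers kinetically. The 3'-mono ether (2S)-7-O-MOM-3'-O-(2-methylbut-3-en-2-yl)hesperetin F1 forms first and, if the 5-OH lags, is isolated and resubmitted. The sequence comes back to the route at 8 and makes step 3 unnecessary.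

Step 5. Acid may add the neighbouring phenols (O5, O7, O3') across the prenyl double bonds to give chromans in competition with acetal cleavage. The fallback sets out from 6 and removes the MOM group there, where neither a prenyl alkene nor an acid-labile tertiary allyl ether is present. Methanolic HCl at rt should give the free 7-phenol (2S)-5,3'-bis-O-(2-methylbut-3-yn-2-yl)hesperetin F4. Lindlar semi-hydrogenation as in step 3 gives (2S)-5,3'-bis-O-(2-methylbut-3-en-2-yl)hesperetin F5, and the thermal double Claisen rearrangement of step 4 on this free phenol comes back to the route directly at 11, with no acid after the prenyl groups exist.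

Further compounds
F1 | step 2 | (2S)-5-hydroxy-2-[4-methoxy-3-(2-methylbut-3-en-2-yloxy)phenyl]-7-(methoxymethoxy)chroman-4-one | COc1ccc([C@@H]2CC(=O)c3c(O)cc(OCOC)cc3O2)cc1OC(C)(C)C=C
F2 | step 4 | (2S)-5-(allyloxy)-2-[3-(allyloxy)-4-methoxyphenyl]-7-(methoxymethoxy)chroman-4-one | COc1ccc([C@@H]2CC(=O)c3c(OCC=C)cc(OCOC)cc3O2)cc1OCC=C
F3 | step 4 | (2S)-6-allyl-2-(2-allyl-3-hydroxy-4-methoxyphenyl)-5-hydroxy-7-(methoxymethoxy)chroman-4-one | COc1ccc([C@@H]2CC(=O)c3c(O)c(CC=C)c(OCOC)cc3O2)c(CC=C)c1O
F4 | step 5 | (2S)-7-hydroxy-2-[4-methoxy-3-(2-methylbut-3-yn-2-yloxy)phenyl]-5-(2-methylbut-3-yn-2-yloxy)chroman-4-one | COc1ccc([C@@H]2CC(=O)c3c(OC(C)(C)C#C)cc(O)cc3O2)cc1OC(C)(C)C#C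
F5 | step 5 | (2S)-7-hydroxy-2-[4-methoxy-3-(2-methylbut-3-en-2-yloxy)phenyl]-5-(2-methylbut-3-en-2-yloxy)chroman-4-one | COc1ccc([C@@H]2CC(=O)c3c(OC(C)(C)C=C)cc(O)cc3O2)cc1OC(C)(C)C=C
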